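**Retrosynthetic overview**
1. The target comes from its C3‑methoxycarbonyl derivative by dealkoxycarbonylation; the ester is there only to block C3 of the phloroglucinol ring.
2. Ring B (the C1–C8 bond that closes the bicyclo[3.3.1]nonane) comes from capture of a C8 tertiary cation/ion pair by C1 of a dearomatized acylphloroglucinol, the ring closure proposed for PPAP biosynthesis.
3. The dearomatized precursor comes from two C‑alkylations at C5 of an aromatic acylphloroglucinol ester: first by a chiral 1,3‑cyclic sulfate (C5–C6 bond; its tertiary sulfate end is the latent C8 cation), then by prenyl bromide, all in one flask with the ring closure.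
4. The cyclic sulfate comes from a 1,3‑diol, made from (2R,3S)‑epoxynerol and a prenyl nucleophile (C7 set by inversion, C8–O kept), itself from nerol by Sharpless epoxidation.
5. Ring order: ring A is the purchased benzene ring and is never built; ring B is the only ring formed, in step 5 of 6.

Assumption: bicyclic compounds are numbered as in the target name (C1 acyl bridgehead, C2 ketone, C3, C4 enol carbon, C5 prenyl bridgehead, C6 CH2, C7, C8 quaternary, C9 bridging ketone), and the labels C1–C9 are also used for the atoms that become these carbons in earlier intermediates.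

**Route**

Step 1
Reactants: 1 methyl 2,4,6-trihydroxybenzoate; 2 2-methylpropanoyl chloride
Product: 3 methyl 2,4,6-trihydroxy-3-(2-methylpropanoyl)benzoate
Conditions: AlCl3 (3.5 equiv), PhNO2, 0 → 45 °C; ice/HCl
Reagents that add atoms: none
Why: Friedel–Crafts acylation at one of the two equivalent free ring positions of the electron‑rich arene gives a single regioisomer, the new ketone deactivates the ring so the last CH (future C5) stays free while the ester occupies the future C3, and no stereocenter is formed.

Step 2
Reactants: 4 nerol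
Product: 5 (2R,3S)-2,3-epoxynerol
Conditions: Ti(OiPr)4 (5 mol %), D-(−)-diethyl tartrate (6 mol %), t-BuOOH (1.5 equiv), 4 Å molecular sieves, CH2Cl2, −20 °C
Reagents that add atoms: tert-butyl hydroperoxide, CC(C)(C)OO
Why: Sharpless asymmetric epoxidation touches only the allylic alcohol alkene, the D-(−)-tartrate catalyst delivers oxygen to the face that gives the (2R,3S) epoxide (future C7 and C8), and the Z geometry of nerol is what, after inversion at C7 (step 3) and at C8 (step 5), gives the natural C7/C8 relationship.

Step 3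
Reactants: 5 (2R,3S)-2,3-epoxynerol; 6 (3-methylbut-2-en-1-yl)magnesium chloride
Product: 7 (2S,3S)-3,7-dimethyl-2-(3-methylbut-2-en-1-yl)oct-6-ene-1,3-diol
Conditions: 6 (3.0 equiv), CuI (10 mol %), THF, −40 → −10 °C; aq. NH4Cl
Reagents that add atoms: none
Why: Copper‑catalysed SN2 opening of the 2,3‑epoxy alcohol occurs at C2 because C3 is fully substituted, the allylic organocopper couples through its unsubstituted α‑carbon, and the inversion at C2 sets the future C7 as S while the tertiary C–O stereocenter (future C8) is untouched.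

Step 4
Reactants: 7 (2S,3S)-3,7-dimethyl-2-(3-methylbut-2-en-1-yl)oct-6-ene-1,3-diol
Product: 8 (4S,5S)-4-methyl-5-(3-methylbut-2-en-1-yl)-4-(4-methylpent-3-en-1-yl)-1,3,2-dioxathiane 2,2-dioxide
Conditions: NaH (2.2 equiv), THF, 0 °C; 1,1'-sulfonyldiimidazole (1.1 equiv), −20 °C → rt; used cold
Reagents that add atoms: 1,1'-sulfonyldiimidazole, O=S(=O)(n1ccnc1)n1ccnc1
Why: Double sulfonyl transfer from the dialkoxide closes the six‑membered cyclic sulfate without any oxidation (the usual SOCl2 then RuO4 sequence would cleave the alkenes), no stereocenter is touched, and the product holds a primary SN2 site (C6) and a latent tertiary cation (C8) in one reagent.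

Step 5
Reactants: 3 methyl 2,4,6-trihydroxy-3-(2-methylpropanoyl)benzoate; 8 the (4S,5S) cyclic sulfate; 9 1-bromo-3-methylbut-2-ene
Product: 12 methyl (1S,5R,7S,8R)-4-hydroxy-8-methyl-5,7-bis(3-methylbut-2-en-1-yl)-8-(4-methylpent-3-en-1-yl)-1-(2-methylpropanoyl)-2,9-dioxobicyclo[3.3.1]non-3-ene-3-carboxylate, via aryl alkyl sulfate 10 (not isolated), via dearomatized alkyl sulfate 11 (not isolated)
Conditions: LiN(SiMe3)2 (3.0 equiv), THF, −78 → 0 °C; 8, 0 °C; LiN(SiMe3)2 (1.0 equiv) then 9, 0 °C; THF removed cold, (CF3)2CHOH, 0 → 25 °C; 1 M HCl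
Reagents that add atoms: none
Why: Proposed new method: the cyclic sulfate serves as a pyrophosphate‑like 1,3‑bis‑electrophile in a one‑flask threefold alkylation, in which the lithium trianion of 3 is C‑alkylated at its only free ring carbon by SN2 opening of 8 at CH2 (closest known: C‑alkylation of acylphloroglucinol polyanions by primary triflates and carbanion openings of cyclic sulfates), prenyl bromide then alkylates the same carbon with dearomatization (as in lupulone‑type gem‑dialkylations) to give 11 together with its C5 epimer (no facial control expected), and in (CF3)2CHOH, which ionizes the tertiary lithium alkyl sulfate and hydrogen‑bonds the enolate oxygens, the contact ion pair is captured by the tricarbonyl enolate carbon C1 through a chair transition state with the C7 prenyl group equatorial and the sulfate leaving anti, so that C8 is inverted from S to R (closest known: stereoinvertive SN1 substitution of tertiary esters, the acid‑mediated cation cyclization of dearomatized acylphloroglucinols, and the invertive tertiary epoxide opening by an enol ether carbon used for the hyperforin core; a free cation would still favour the same chair with the larger homoprenyl group equatorial); only epimer 11 can reach C1 through this chair, which fixes C1 and C5 relative to C7 and C8, whereas its C5 epimer closes at the ester‑bearing carbon or on oxygen and is separated, so the yield cannot exceed 50 %.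

Step 6
Reactants: 12 the C3 methyl ester
Product: 13 (1R,5R,7S,8R)-4-hydroxy-8-methyl-5,7-bis(3-methylbut-2-en-1-yl)-8-(4-methylpent-3-en-1-yl)-1-(2-methylpropanoyl)bicyclo[3.3.1]non-3-ene-2,9-dione
Conditions: LiCl (10 equiv), H2O (2 equiv), DMSO, 120 °C; dilute HCl work-up
Reagents that add atoms: none
Why: Krapcho dealkoxycarbonylation, in which chloride demethylates the ester and the resulting 2‑carboxy‑1,3‑dione loses CO2 to the enol (hydrogen from water), uses the LiCl/DMSO conditions that PPAP cores tolerate in final O‑demethylations, and none of the four stereocenters (two quaternary bridgeheads, quaternary C8, non‑enolizable C7) can epimerize.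

**Compound list**

1 | methyl 2,4,6-trihydroxybenzoate | COC(=O)c1c(O)cc(O)cc1O | starting material
2 | 2-methylpropanoyl chloride (isobutyryl chloride) | CC(C)C(=O)Cl | starting material
3 | methyl 2,4,6-trihydroxy-3-(2-methylpropanoyl)benzoate | COC(=O)c1c(O)cc(O)c(C(=O)C(C)C)c1O | intermediate
4 | nerol, (2Z)-3,7-dimethylocta-2,6-dien-1-ol | CC(C)=CCC/C(C)=C\CO | starting material
5 | (2R,3S)-2,3-epoxynerol, [(2R,3S)-3-methyl-3-(4-methylpent-3-en-1-yl)oxiran-2-yl]methanol | CC(C)=CCC[C@]1(C)O[C@@H]1CO | intermediate
6 | (3-methylbut-2-en-1-yl)magnesium chloride, Me2C=CHCH2MgCl, commercial THF solution | CC(C)=CC[Mg]Cl | starting material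
7 | (2S,3S)-3,7-dimethyl-2-(3-methylbut-2-en-1-yl)oct-6-ene-1,3-diol | CC(C)=CCC[C@](C)(O)[C@@H](CC=C(C)C)CO | intermediate
8 | (4S,5S)-4-methyl-5-(3-methylbut-2-en-1-yl)-4-(4-methylpent-3-en-1-yl)-1,3,2-dioxathiane 2,2-dioxide | CC(C)=CCC[C@]1(C)OS(=O)(=O)OC[C@@H]1CC=C(C)C | intermediate
9 | 1-bromo-3-methylbut-2-ene (prenyl bromide) | CC(C)=CCBr | starting material
10 | methyl 3-[(2S,3S)-3,7-dimethyl-2-(3-methylbut-2-en-1-yl)-3-(sulfooxy)oct-6-en-1-yl]-2,4,6-trihydroxy-5-(2-methylpropanoyl)benzoate (lithium salt in the flask, drawn protonated) | CC(C)=CCC[C@](C)(OS(=O)(=O)O)[C@@H](CC=C(C)C)Cc1c(O)c(C(=O)OC)c(O)c(C(=O)C(C)C)c1O | intermediate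
11 | methyl (3R)-3-[(2S,3S)-3,7-dimethyl-2-(3-methylbut-2-en-1-yl)-3-(sulfooxy)oct-6-en-1-yl]-2,6-dihydroxy-3-(3-methylbut-2-en-1-yl)-5-(2-methylpropanoyl)-4-oxocyclohexa-1,5-diene-1-carboxylate (lithium salt in the flask, drawn protonated; the ring quaternary carbon is the future C5; formed beside its C5 epimer) | CC(C)=CCC[C@](C)(OS(=O)(=O)O)[C@@H](CC=C(C)C)C[C@@]1(CC=C(C)C)C(=O)C(C(=O)C(C)C)=C(O)C(C(=O)OC)=C1O | intermediate
12 | methyl (1S,5R,7S,8R)-4-hydroxy-8-methyl-5,7-bis(3-methylbut-2-en-1-yl)-8-(4-methylpent-3-en-1-yl)-1-(2-methylpropanoyl)-2,9-dioxobicyclo[3.3.1]non-3-ene-3-carboxylate (same shape as 13; C1 is labelled S only because the ester raises the CIP rank of C2) | CC(C)=CCC[C@]1(C)[C@@H](CC=C(C)C)C[C@@]2(CC=C(C)C)C(=O)[C@]1(C(=O)C(C)C)C(=O)C(C(=O)OC)=C2O | intermediate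
13 | (1R,5R,7S,8R)-4-hydroxy-8-methyl-5,7-bis(3-methylbut-2-en-1-yl)-8-(4-methylpent-3-en-1-yl)-1-(2-methylpropanoyl)bicyclo[3.3.1]non-3-ene-2,9-dione | CC(C)=CCC[C@]1(C)[C@@H](CC=C(C)C)C[C@@]2(CC=C(C)C)C(=O)[C@]1(C(=O)C(C)C)C(=O)C=C2O | target

**Step count and risks**

Total steps: 6. Longest linear sequence: 5 (4 → 5 → 7 → 8 → 12 → 13).

The three steps most likely to fail:

Step 5 is the most uncertain. The cyclic sulfate may alkylate oxygen instead of carbon, and the C8 ion pair may collapse on O4/O9 to give cyclic enol ethers or eliminate. C5 is also formed without facial control, so at best half of the material can close. Fallback: keep the two alkylations but change the ring‑closing nucleophile from the lithium enolate to a silyl enol ether. Setting out from intermediate 11 in the same flask, Me3SiOTf and 2,6‑lutidine in CH2Cl2 at −78 °C silylate both enolate oxygens and the sulfate to give the bis(trimethylsilyl) enol ether trimethylsilyl sulfate F1. On warming to 0 °C the silyl sulfate ionizes and the silyl enol ether carbon C1, with the oxygens blocked, attacks the tertiary centre (tertiary alkylation of a silyl enol ether, Mukaiyama/Reetz type) to give the trimethylsilyl enol ether F2. Aqueous work‑up hydrolyses F2 to 12, where the route is rejoined.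

Step 4 may fail because the tertiary alkoxide can displace the primary imidazolylsulfonate to give an oxetane, or because the tertiary cyclic sulfate ionizes on handling. Fallback: activate only the primary hydroxyl and generate the C8 cation from the free tertiary alcohol. Setting out from diol 7, Tf2O and 2,6‑di‑tert‑butylpyridine (CH2Cl2, −78 °C) give the hydroxy triflate F3, which is used cold in place of 8. The trianion of 3 (LiN(SiMe3)2, THF) is C‑alkylated to the aryl tertiary alcohol F4, and prenylation with 9 gives the dearomatized tertiary alcohol F5 (both C5 epimers). F5 is cyclized in HCO2H at room temperature, a Brønsted‑acid cation cyclization in which O‑alkylation is reversible and C8 is controlled only by the chair preference for an equatorial homoprenyl group. This returns to the route at 12.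

Step 3 may fail because the prenyl nucleophile can couple through its γ‑carbon (1,1‑dimethylallyl product) or open the epoxide at C3. Fallback: use an unsubstituted allyl nucleophile and build the prenyl group by olefin metathesis. Setting out from 5, CH2=CHCH2MgBr with CuI (10 mol %) opens C2 with inversion to give the 2‑allyl diol F6. Cross‑metathesis with 2‑methylbut‑2‑ene (second‑generation Grubbs catalyst, CH2Cl2, 40 °C; the trisubstituted alkene already present is inert) converts allyl into prenyl, returning to the route at 7.

Further compounds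
F1 | step 5 | bis(trimethylsilyl) enol ether trimethylsilyl sulfate of 11 (C9 and C4 oxygens silylated, C2 ketone) | CC(C)=CCC[C@](C)(OS(=O)(=O)O[Si](C)(C)C)[C@@H](CC=C(C)C)C[C@@]1(CC=C(C)C)C(O[Si](C)(C)C)=C(C(=O)C(C)C)C(=O)C(C(=O)OC)=C1O[Si](C)(C)C
F2 | step 5 | C4 trimethylsilyl enol ether of 12 | CC(C)=CCC[C@]1(C)[C@@H](CC=C(C)C)C[C@@]2(CC=C(C)C)C(=O)[C@]1(C(=O)C(C)C)C(=O)C(C(=O)OC)=C2O[Si](C)(C)C
F3 | step 4 | (2S,3S)-3-hydroxy-3,7-dimethyl-2-(3-methylbut-2-en-1-yl)oct-6-en-1-yl trifluoromethanesulfonate | CC(C)=CCC[C@](C)(O)[C@@H](CC=C(C)C)COS(=O)(=O)C(F)(F)F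
F4 | step 4 | methyl 2,4,6-trihydroxy-3-[(2S,3S)-3-hydroxy-3,7-dimethyl-2-(3-methylbut-2-en-1-yl)oct-6-en-1-yl]-5-(2-methylpropanoyl)benzoate | CC(C)=CCC[C@](C)(O)[C@@H](CC=C(C)C)Cc1c(O)c(C(=O)OC)c(O)c(C(=O)C(C)C)c1O
F5 | step 4 | methyl (3R)-2,6-dihydroxy-3-[(2S,3S)-3-hydroxy-3,7-dimethyl-2-(3-methylbut-2-en-1-yl)oct-6-en-1-yl]-3-(3-methylbut-2-en-1-yl)-5-(2-methylpropanoyl)-4-oxocyclohexa-1,5-diene-1-carboxylate (formed beside its C5 epimer) | CC(C)=CCC[C@](C)(O)[C@@H](CC=C(C)C)C[C@@]1(CC=C(C)C)C(=O)C(C(=O)C(C)C)=C(O)C(C(=O)OC)=C1O
F6 | step 3 | (2S,3S)-3,7-dimethyl-2-(prop-2-en-1-yl)oct-6-ene-1,3-diol | CC(C)=CCC[C@](C)(O)[C@@H](CC=C)CO
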